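**Retrosynthetic overview**
- The hydroxy-methoxy-quinone is taken back to a 2,3,5,6-tetramethoxyphenyl group: one vinylogous ester is hydrolysed last, after oxidative demethylation of the arene.
- The strategy rests on rings A and B (C1–C10) with the contiguous stereocentres C8, C9 (quaternary) and C10 and the C5=C6 alkene. This is a drimane in which the C10 methyl sits on C9, H9 on C8 and H5 on C10, with the gem-dimethyl group at C4 untouched.
- Reversing these three shifts and breaking C4–C5 and C9–C10 gives an achiral (2E,6E)-farnesyl arene. In the forward sense one enzymatic cationic cyclisation closes ring A, then ring B, and runs the shifts to loss of H6.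
- The farnesyl arene comes from lithiated 1,2,4,5-tetramethoxybenzene and farnesyl bromide (aryl–C11 bond).

Key step: step 3

Remark: drimane numbering is used for the decalin (C11 is the benzylic CH2 on C9). Both starting materials are taken as commercial. No existing cyclase is known to give the termination needed in step 3, so a variant is assumed to come from screening and engineering.

**Step 1**
Reactants: 1 (2E,6E)-farnesol
Product: 2 (2E,6E)-farnesyl bromide
Conditions: PBr3 (0.4 equiv), Et2O, −10 → 0 °C, 30 min; used crude
Reagents that add atoms: phosphorus tribromide, BrP(Br)Br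
Why: Bromination of a primary allylic alcohol with PBr3 goes by SN2 displacement of the phosphite ester at low temperature, which should keep the (2E) geometry and avoid allylic transposition.

**Step 2**
Reactants: 3 1,2,4,5-tetramethoxybenzene; 2 (2E,6E)-farnesyl bromide
Product: 5 1,2,4,5-tetramethoxy-3-[(2E,6E)-3,7,11-trimethyldodeca-2,6,10-trien-1-yl]benzene, via aryllithium 4 (not isolated)
Conditions: 3 (1.2 equiv), n-BuLi (1.05 equiv), TMEDA, THF, 0 °C, 1 h; then 2, −78 °C → rt
Reagents that add atoms: n-butyllithium, [Li]CCCC (lithium of intermediate 4 only)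
Why: Directed ortho-lithiation removes the ring hydrogen flanked by two methoxy groups, and the hindered aryllithium should then alkylate at the primary carbon of the allylic bromide (SN2), leaving all three alkenes and their geometry untouched.

**Step 3**
Reactants: 5 1,2,4,5-tetramethoxy-3-[(2E,6E)-farnesyl]benzene
Product: 10 1,2,4,5-tetramethoxy-3-{[(1R,2S,8aS)-1,2,5,5-tetramethyl-1,2,3,5,6,7,8,8a-octahydronaphthalen-1-yl]methyl}benzene, via drim-8-yl cation 6 (not isolated), via drim-9-yl cation 7 (not isolated), via C10 cation 8 (not isolated), via C5 cation 9 (not isolated)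
Conditions: engineered class 2 terpene cyclase (squalene–hopene cyclase scaffold), E. coli whole cells, citrate buffer pH 6.0, 2-hydroxypropyl-β-cyclodextrin, 35 °C, 72 h
Reagents that add atoms: none
Why: Proposed new method: the aspartic acid of the DXDD motif delivers a proton to C3 on one face of the terminal alkene of the pre-folded (chair–chair) chain, the C5=C10 alkene adds to C4 (6-endo, ring A) and the C8=C9 alkene adds to C10 (6-endo, ring B), both as anti additions that give the trans-fused drim-8-yl cation 6 with 5α-H, 10β-CH3 and 9α-H. If the pocket holds no base near C7, C9 or the C8 methyl and no water near C8, cation 6 should relax by three suprafacial, antiperiplanar 1,2-shifts (H9α to C8 giving 7, the 10β-methyl to C9 giving 8, H5α to C10 giving 9) until a base under C6 removes H6 and leaves the C5=C6 alkene. The closest known reaction types are the squalene–hopene cyclase cyclisation of farnesyl arenes, farnesyl phenols and homofarnesol to drimane-type bicycles and the class 2 diterpene cyclases that carry the labd-13-en-8-yl cation through the same hydride, methyl, hydride shifts to halim-5-ene and clerodane skeletons; their combination on an aryl sesquiterpene is without precedent, so the variant has to be found by screening. The fold and the face of protonation set C5, C9 and C10 of cation 6, and each shift passes this on: α-face arrival of H9 makes C8 (S), β-face arrival of the methyl group makes C9 (R) and α-face arrival of H5 makes C10 (S). The step needs a single enantioface of protonation and a single termination site, both imposed by the pocket; the substrate helps through its (2E,6E) geometry, which fixes the anti relation of the migrating groups, and through the methoxy groups on both ortho carbons of the arene, which block Friedel–Crafts closure onto C8 or C10 and leave no free phenol to form an aryl ether.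

**Step 4**
Reactants: 10 tetramethoxyaryl rearranged drim-5-ene
Product: 11 2,5-dimethoxy-3-{[(1R,2S,8aS)-1,2,5,5-tetramethyl-1,2,3,5,6,7,8,8a-octahydronaphthalen-1-yl]methyl}cyclohexa-2,5-diene-1,4-dione
Conditions: (NH4)2Ce(NO3)6 (2.5 equiv), MeCN/H2O (2:1), 0 °C, 20 min
Reagents that add atoms: water, O
Why: Oxidative demethylation by the tetravalent cerium salt takes two electrons from the electron-rich arene, water adds at a para pair of methoxy-bearing carbons and methanol leaves; either para pair gives the same quinone, and an isolated trisubstituted alkene should be oxidised far more slowly than the arene under these short, cold conditions.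

**Step 5**
Reactants: 11 2,5-dimethoxyquinone
Product: 13 2-hydroxy-5-methoxy-3-{[(1R,2S,8aS)-1,2,5,5-tetramethyl-1,2,3,5,6,7,8,8a-octahydronaphthalen-1-yl]methyl}cyclohexa-2,5-diene-1,4-dione, via potassium quinonolate 12 (not isolated)
Conditions: 2 M KOH, MeOH/H2O, 0 °C → rt; then 1 M HCl to pH 3
Reagents that add atoms: potassium hydroxide, [K+].[OH-]
Why: Addition–elimination of hydroxide at a vinylogous ester should take place at the methoxy carbon next to the side chain, because that methoxy group is twisted out of the ring plane and donates less; the acidic product is held as the electron-rich quinonolate 12, which resists a second hydrolysis, and the basic medium leaves the C5=C6 alkene and the three stereocentres alone.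

**Compound list**
1 | (2E,6E)-farnesol | CC(C)=CCC/C(C)=C/CC/C(C)=C/CO | starting material
2 | (2E,6E)-farnesyl bromide | CC(C)=CCC/C(C)=C/CC/C(C)=C/CBr | intermediate
3 | 1,2,4,5-tetramethoxybenzene | COc1cc(OC)c(OC)cc1OC | starting material
4 | (2,3,5,6-tetramethoxyphenyl)lithium | [Li]c1c(OC)c(OC)cc(OC)c1OC | intermediate
5 | 1,2,4,5-tetramethoxy-3-[(2E,6E)-3,7,11-trimethyldodeca-2,6,10-trien-1-yl]benzene | COc1cc(OC)c(OC)c(C/C=C(C)/CC/C=C(C)/CCC=C(C)C)c1OC | intermediate
6 | enzyme-bound 11-(2,3,5,6-tetramethoxyphenyl)drim-8-yl cation (5α-H, 9α-H, 10β-CH3) | COc1cc(OC)c(OC)c(C[C@H]2[C+](C)CC[C@H]3C(C)(C)CCC[C@]23C)c1OC | intermediate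
7 | enzyme-bound 11-aryl-drim-9-yl cation (8α-H, 8β-CH3, 5α-H, 10β-CH3) | COc1cc(OC)c(OC)c(C[C+]2[C@@H](C)CC[C@H]3C(C)(C)CCC[C@]23C)c1OC | intermediate
8 | enzyme-bound C10 cation of the methyl-shifted skeleton (9β-CH3, 9α-CH2Ar, 8β-CH3, 5α-H) | COc1cc(OC)c(OC)c(C[C@@]2(C)[C+]3CCCC(C)(C)[C@@H]3CC[C@@H]2C)c1OC | intermediate
9 | enzyme-bound C5 cation of the methyl-shifted skeleton (10α-H, 9β-CH3, 8β-CH3) | COc1cc(OC)c(OC)c(C[C@@]2(C)[C@@H]3CCCC(C)(C)[C+]3CC[C@@H]2C)c1OC | intermediate
10 | 1,2,4,5-tetramethoxy-3-{[(1R,2S,8aS)-1,2,5,5-tetramethyl-1,2,3,5,6,7,8,8a-octahydronaphthalen-1-yl]methyl}benzene, i.e. (8S,9R,10S)-11-aryl-15(10→9)-abeo-drim-5-ene | COc1cc(OC)c(OC)c(C[C@@]2(C)[C@@H]3CCCC(C)(C)C3=CC[C@@H]2C)c1OC | intermediate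
11 | 2,5-dimethoxy-3-{[(1R,2S,8aS)-1,2,5,5-tetramethyl-1,2,3,5,6,7,8,8a-octahydronaphthalen-1-yl]methyl}cyclohexa-2,5-diene-1,4-dione | COC1=CC(=O)C(OC)=C(C[C@@]2(C)[C@@H]3CCCC(C)(C)C3=CC[C@@H]2C)C1=O | intermediate
12 | potassium 4-methoxy-3,6-dioxo-2-{[(1R,2S,8aS)-1,2,5,5-tetramethyl-1,2,3,5,6,7,8,8a-octahydronaphthalen-1-yl]methyl}cyclohexa-1,4-dien-1-olate | COC1=CC(=O)C([O-])=C(C[C@@]2(C)[C@@H]3CCCC(C)(C)C3=CC[C@@H]2C)C1=O.[K+] | intermediate
13 | 2-hydroxy-5-methoxy-3-{[(1R,2S,8aS)-1,2,5,5-tetramethyl-1,2,3,5,6,7,8,8a-octahydronaphthalen-1-yl]methyl}cyclohexa-2,5-diene-1,4-dione (CNP0348245.1) | COC1=CC(=O)C(O)=C(C[C@@]2(C)[C@@H]3CCCC(C)(C)C3=CC[C@@H]2C)C1=O | target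

**Total step count:** 5
**Longest linear sequence:** 5 steps (1 → 2 → 5 → 10 → 11 → 13)

**Steps most likely to fail**

1. Step 3. The cascade may end early by loss of a proton at C7, C9 or the C8 methyl, or by capture of water at C8, giving unrearranged drimanes. It may also stall after two shifts and lose H5 or H1 from C10, or the bulky tetramethoxyaryl head group may not be accommodated, giving no turnover. The fallback uses known chemistry, sets out from 3 and comes back at 10. 2,2-Dimethylcyclohexanone is converted with LiN(iPr)2 and PhNTf2 into 6,6-dimethylcyclohex-1-en-1-yl trifluoromethanesulfonate F1. Stille coupling of F1 with tributyl(vinyl)stannane (Pd(PPh3)4, a zerovalent palladium complex, LiCl, THF, reflux) gives 6,6-dimethyl-1-vinylcyclohexene F2. An exo-selective Diels–Alder reaction of F2 with (E)-2-methylbut-2-enal under a chiral oxazaborolidinium Lewis acid (CH2Cl2, −78 → −20 °C) should give (1R,2S,8aR)-1,2,5,5-tetramethyl-1,2,3,5,6,7,8,8a-octahydronaphthalene-1-carbaldehyde F3. In this reaction the "ortho" orientation joins the formyl-bearing carbon to C10, the (E)-dienophile fixes the cis C8/C9 methyl groups, the exo mode places the formyl carbon syn to H10, and the catalyst selects the enantiomer. Aryllithium 4, made from 3 as in step 2, adds to F3 to give the benzylic carbinol F4 as a mixture of carbinol epimers, both of which serve. The carbinol is converted with NaH, CS2 and MeI into the S-methyl xanthate F5, and Barton–McCombie reduction (Bu3SnH, AIBN, toluene, 90 °C) gives 10. The same sequence would supply authentic 10 as the reference for the cyclase screen.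

2. Step 5. Hydroxide may not discriminate between the two vinylogous ester positions, or hydrolysis may run on to the dihydroxyquinone. The fallback sets out from 11 and comes back at 13. Both methoxy groups are hydrolysed on purpose (NaOH, aqueous EtOH, 60 °C, then acid) to the 2,5-dihydroxy-3-alkyl-1,4-benzoquinone F6. F6 is then mono-esterified with MeOH and a trace of HCl at room temperature, where the unhindered vinylogous acid flanked by the ring hydrogen should react faster than the one next to the neopentyl-type side chain.

3. Step 4. The cerium oxidant may attack the C5=C6 alkene, or oxidation may go through an ortho pair of methoxy groups; an ortho-quinone of this kind still carries the vinylogous ester next to the side chain and should converge on 13 in step 5. The fallback sets out from 10 and comes back at 11. Constant-current anodic oxidation of 10 (Pt anode, 1% KOH in MeOH, 0 °C) gives the quinone bis(dimethyl ketal) F7, selected by the low oxidation potential of the arene. Mild hydrolysis of F7 (aqueous AcOH, THF, 0 °C) releases quinone 11 without a chemical oxidant.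

**Further compounds**
F1 | step 3 | 6,6-dimethylcyclohex-1-en-1-yl trifluoromethanesulfonate | CC1(C)CCCC=C1OS(=O)(=O)C(F)(F)F
F2 | step 3 | 6,6-dimethyl-1-vinylcyclohexene | C=CC1=CCCCC1(C)C
F3 | step 3 | (1R,2S,8aR)-1,2,5,5-tetramethyl-1,2,3,5,6,7,8,8a-octahydronaphthalene-1-carbaldehyde | O=C[C@@]1(C)[C@@H]2CCCC(C)(C)C2=CC[C@@H]1C
F4 | step 3 | (2,3,5,6-tetramethoxyphenyl)[(1R,2S,8aR)-1,2,5,5-tetramethyl-1,2,3,5,6,7,8,8a-octahydronaphthalen-1-yl]methanol, carbinol epimers | COc1cc(OC)c(OC)c(C(O)[C@@]2(C)[C@@H]3CCCC(C)(C)C3=CC[C@@H]2C)c1OC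
F5 | step 3 | O-{(2,3,5,6-tetramethoxyphenyl)[(1R,2S,8aR)-1,2,5,5-tetramethyl-1,2,3,5,6,7,8,8a-octahydronaphthalen-1-yl]methyl} S-methyl carbonodithioate | COc1cc(OC)c(OC)c(C(OC(=S)SC)[C@@]2(C)[C@@H]3CCCC(C)(C)C3=CC[C@@H]2C)c1OC
F6 | step 5 | 2,5-dihydroxy-3-{[(1R,2S,8aS)-1,2,5,5-tetramethyl-1,2,3,5,6,7,8,8a-octahydronaphthalen-1-yl]methyl}cyclohexa-2,5-diene-1,4-dione | OC1=CC(=O)C(O)=C(C[C@@]2(C)[C@@H]3CCCC(C)(C)C3=CC[C@@H]2C)C1=O
F7 | step 4 | 1,3,3,4,6,6-hexamethoxy-5-{[(1R,2S,8aS)-1,2,5,5-tetramethyl-1,2,3,5,6,7,8,8a-octahydronaphthalen-1-yl]methyl}cyclohexa-1,4-diene | COC1=CC(OC)(OC)C(OC)=C(C[C@@]2(C)[C@@H]3CCCC(C)(C)C3=CC[C@@H]2C)C1(OC)OC
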